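## The problem

Compound 18 is a flavanone: the phloroglucinol-derived ring A (5-OH, 7-OMe) is fused to the dihydropyranone ring C, and C2 of ring C carries ring B. Ring B is the difficult part. It has four contiguous substituents, C1' (ring C), C2' (geranyl), C3' (OMe) and C4' (OMe), and the ten-carbon chain sits in the most crowded position, between the heterocycle and an oxygen. There is one stereocentre, C2 (S), and nothing else in the molecule can control it, so it has to come from a chiral catalyst. Because C2 is benzylic, oxygen-bearing and β to the C4 ketone, base opens ring C by retro-oxa-Michael reaction and racemises it, so C2 should be set late and see no base afterwards. The geranyl chain (two trisubstituted alkenes, one benzylic–allylic CH2, defined E geometry) rules out catalytic hydrogenation and strong Lewis or Brønsted acids, which would trigger cation–olefin cyclisation or HX addition. The chelated 5-OH must end free beside three methyl ethers, so it is better carried under a group that leaves in dilute acid than as a methyl ether needing boron or aluminium halides. The enabling feature is that, at the flavone oxidation level, a two-carbon alkyne on C2 (the future C1' and C6') is conjugated through C2=C3 to C4=O and is therefore an acceptor. The remaining ring B carbons C2'–C5', with the 3',4'-oxygens and the chain on C2', are a 1-alkyl-2,3-dioxygenated butadiene, and the flavone that results is the substrate for an asymmetric conjugate reduction that sets C2.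

## Retrosynthesis

**18 from 17.** The last cut is the O–CH2 bond of a methoxymethyl (MOM) ether on O5. A 5-methyl ether would have to be cleaved by BCl3-type reagents in the presence of the geranyl alkenes and the C2 stereocentre. The MOM acetal peri to the carbonyl falls off in dilute acid, which does not epimerise flavanones. The forward step only has to be short and cool.

**17 from 16.** The C2–H bond is cut, which removes the only stereocentre and leaves the flat, achiral flavone 16. Catalytic hydrogenation would also reduce the chain. Oxa-Michael closure of a chalcone is reversible and hard to render selective on an unactivated substrate. A ligated copper hydride touches only the conjugated C2=C3 bond. The forward reaction must deliver hydride to the Re face of C2 and leave the isolated alkenes alone.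

**16 from 15.** The two O–CH3 bonds of ring B are cut. The catechol oxygens arrive as silyl ethers from the diene, and a one-pot fluoride/MeI exchange turns them into the methyl ethers without handling a free catechol.

**15 from 8 and 13 (through 14).** Ring B is cut at C1'–C2' and C5'–C6'. The neighbouring cuts are weaker:
- Cutting C2–C1' leaves a tetrasubstituted arene that still has to be made by directed metalation.
- Cutting C2'–CH2 asks for an allyl cross-coupling at a doubly flanked position, with α/γ and E/Z scrambling.

The chosen cut gives two unbranched fragments, the ethynylchromone 8 and the bis(silyloxy)diene 13. The position of the chain is fixed by construction, since it is the alkylated methyl of a diketone. The forward reaction must show ortho regiochemistry (substituted diene terminus to the internal alkyne carbon), and the cyclohexadiene 14 must be dehydrogenated. tert-Butyldimethylsilyl (TBS) enol ethers are chosen over trimethylsilyl so that 13 survives long heating and 15 can be chromatographed.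

**8 from 7, 6, 5, 4, and 4 from 1 and 2 (through 3).** The alkyne is cut back by one carbon to aldehyde 7 (Seyferth–Gilbert homologation), and 7 comes from alcohol 6 and ester 5. The MOM group is put on the chelated hydroxyl of ester 4. Ring C of 4 is cut at O1–C2 and C2–C3, which is the classical Claisen condensation of acetophenone 1 with diethyl oxalate 2 and acid cyclodehydration of the diketo ester 3. Starting from the 2',6'-dihydroxy compound gives the free 5-OH directly, so no selective demethylation is ever needed.

**13 from 12, 11, and 11 from 9 and 10.** The diene is the double silyl enol ether of the 1,2-diketone 12. Diketone 12 is cut at the bond between its α-carbon and C1 of the geranyl group. Butane-2,3-dione itself would self-condense, so its commercial mono-ketal 9, which has a single enolisable methyl, is alkylated with geranyl bromide 10 to give 11, and the ketal is then hydrolysed.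

## Roads not taken

**Alternative 1:** The cut is C2–C3 of ring C. A racemic 4-methylidene-1,3-benzodioxine A2 would be ionised by a silylium Lewis acid paired with a chiral imidodiphosphorimidate anion and would reclose through carbon (Petasis–Ferrier rearrangement) to the bromo-flavanone A1.
- Merits: the step is stereoconvergent and catalytic, and it forms a C–C bond and the C2 stereocentre together. No reduction of a hindered flavone is needed. In the way the stereocentre is set, this road is better than the chosen one.
- Weak points: the geranyl chain is still missing. It would have to be coupled to the aryl bromide of A1, which is flanked by ring C and a methoxy group, using an allyl-type metal reagent prone to α/γ and E/Z scrambling. The coupling would run on a flavanone that base and heat open and racemise. The 5-methyl ether of A1 must also be cleaved selectively with a Lewis acid once the chain is present. The catalyst class is specialised.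
- Comparison: the chosen plan sets against this that ring B is built with the chain already in place, that no cross-coupling or demethylation touches the chiral flavanone, and that its stereo-step uses a commercial ligand.

**Alternative 2:** The cut is C4a–C5, so ring A is made last. Heating the dioxinone-tethered dihydropyranone A4 would expel acetone, and the acylketene would be captured by the nucleophilic enol-ether carbon of the pyranone. Enolisation then aromatises ring A to the 5,7-dihydroxyflavanone A3.
- Merits: the 5-OH appears free without any protecting group. The stereocentre could be set early, for example by a catalytic asymmetric hetero-Diels–Alder reaction of aldehyde A5. No late asymmetric reduction is needed. On these two points this road is as good as or better than the chosen one.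
- Weak points: A3 still needs a selective 7-O-methylation on a base-labile flavanone. A4 takes many steps to assemble. The key step does nothing for the real difficulty, the contiguous substitution of ring B, which is pushed into a separate synthesis of A5. The stereocentre must also survive the thermolysis.
- Comparison: the chosen plan spends its key step on ring B and is shorter overall. In return it accepts a late reduction of a hindered flavone.

**Alternative 3:** The cuts are O1–C2 and C3–C4. A chiral phosphoric acid would turn the acetal A8 into an ortho-quinone methide, which would add the styrene A7 in a hetero-Diels–Alder reaction to give the chroman A6.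
- Merits: this is the most convergent union. Ring C and the C2 stereocentre are formed in one catalytic step from two simple fragments, and in convergence it is better than the chosen plan.
- Weak points: A6 has the wrong oxidation level at C4. The benzylic methyl ether must be oxidised to the ketone in the presence of the allylic and benzylic positions of the chain, and the 5-methyl ether must then be cleaved. The cationic quinone methide and the acid are exposed to the nucleophilic trisubstituted alkenes of the chain (Prins-type capture). The ortho chain twists the styrene out of conjugation, which lowers its reactivity and the selectivity. A7 again requires A5 or an equivalent, so ring B is not solved.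
- Comparison: the chosen plan reaches the C4 ketone directly, keeps the chain away from cationic chemistry until one brief dilute-acid step, and builds ring B in the key step.

Key step: step 9

Remark on nomenclature: geranyl = (2E)-3,7-dimethylocta-2,6-dien-1-yl. Primed locants refer to ring B.

Assumption: the sense of induction in step 11 is assigned by analogy with other 2-substituted chromones. (S)-DTBM-SEGPHOS is written for the ligand antipode that delivers hydride to the Re face of C2 (2S product), and the antipode is exchanged if the sense proves opposite.

Assumption: 1 and 9 are taken as commercially available.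

## Route

Step 1
Reactants: 1 1-(2,6-dihydroxy-4-methoxyphenyl)ethanone (2',6'-dihydroxy-4'-methoxyacetophenone); 2 diethyl oxalate
Product: 4 ethyl 5-hydroxy-7-methoxy-4-oxo-4H-chromene-2-carboxylate, via diketo ester 3 (not isolated)
Conditions: NaOEt, EtOH, reflux; then conc. HCl, EtOH, reflux
Reagents that add atoms: none
Why: Crossed Claisen condensation of the acetophenone enolate (as its phenoxide polyanion) with non-enolisable diethyl oxalate should give the 2,4-dioxobutanoate 3, and acid closes ring C by attack of a phenol oxygen on the C2 ketone and dehydration (classical chromone-2-carboxylate synthesis). The two ortho hydroxyls of 1 are equivalent, so a single chromone is expected, with the remaining hydroxyl peri to C4=O.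

Step 2
Reactants: 4 ethyl 5-hydroxy-7-methoxy-4-oxo-4H-chromene-2-carboxylate
Product: 5 ethyl 7-methoxy-5-(methoxymethoxy)-4-oxo-4H-chromene-2-carboxylate
Conditions: NaH, MOMCl, DMF, 0 °C to rt
Reagents that add atoms: chloromethyl methyl ether (MOMCl), COCCl
Why: Williamson-type O-alkylation of the sodium 5-phenoxide by the very reactive chloromethyl ether overcomes the low nucleophilicity of the chelated hydroxyl. The acetal should survive hydride, carbonate, heat, DDQ and fluoride, and it is removed at the end by dilute acid, which spares the chain and the stereocentre.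

Step 3
Reactants: 5 ethyl 7-methoxy-5-(methoxymethoxy)-4-oxo-4H-chromene-2-carboxylate
Product: 6 2-(hydroxymethyl)-7-methoxy-5-(methoxymethoxy)-4H-chromen-4-one
Conditions: NaBH4, MeOH/THF, 0 °C
Reagents that add atoms: none
Why: The C2 ester of a chromone is an activated, acrylate-type ester and is reduced by NaBH4 at 0 °C faster than the vinylogous-ester C4 carbonyl, a known chemoselective route to 2-(hydroxymethyl)chromones. A short reaction time at low temperature limits 1,4-reduction of the pyranone.

Step 4
Reactants: 6 2-(hydroxymethyl)-7-methoxy-5-(methoxymethoxy)-4H-chromen-4-one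
Product: 7 7-methoxy-5-(methoxymethoxy)-4-oxo-4H-chromene-2-carbaldehyde
Conditions: DMP, CH2Cl2, 0 °C to rt
Reagents that add atoms: none
Why: Dess–Martin oxidation of the allylic-type primary alcohol should stop at the aldehyde under non-aqueous, nearly neutral conditions that leave the acetal and the pyranone untouched.

Step 5
Reactants: 7 7-methoxy-5-(methoxymethoxy)-4-oxo-4H-chromene-2-carbaldehyde
Product: 8 2-ethynyl-7-methoxy-5-(methoxymethoxy)-4H-chromen-4-one
Conditions: dimethyl (1-diazo-2-oxopropyl)phosphonate, K2CO3, MeOH, 0 °C to rt
Reagents that add atoms: dimethyl (1-diazo-2-oxopropyl)phosphonate (Ohira–Bestmann reagent), COP(=O)(OC)C(=[N+]=[N-])C(C)=O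
Why: Seyferth–Gilbert homologation in its Ohira–Bestmann form: methanolysis of the reagent releases the dimethyl diazomethylphosphonate anion, which adds to the aldehyde and eliminates phosphate to a diazoalkene; loss of N2 and a 1,2-hydrogen shift give the terminal alkyne. Mild carbonate base at low temperature is chosen because the product is a Michael acceptor.

Step 6
Reactants: 9 3,3-dimethoxybutan-2-one; 10 geranyl bromide, (2E)-1-bromo-3,7-dimethylocta-2,6-diene
Product: 11 (6E)-2,2-dimethoxy-7,11-dimethyldodeca-6,10-dien-3-one
Conditions: LiN(i-Pr)2, THF, −78 °C; then 10, DMPU, −78 to 0 °C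
Reagents that add atoms: none
Why: Ketone 9 has a single enolisable position (the acetyl methyl; the ketal carbon carries no hydrogen), so its kinetic lithium enolate should be alkylated by the primary allylic bromide in an SN2 reaction at the unhindered CH2 with the E alkene unchanged. The ketal masks the second carbonyl and removes the self-condensation of butane-2,3-dione.

Step 7
Reactants: 11 (6E)-2,2-dimethoxy-7,11-dimethyldodeca-6,10-dien-3-one
Product: 12 (6E)-7,11-dimethyldodeca-6,10-diene-2,3-dione
Conditions: 1 M aq. HCl, THF, rt
Reagents that add atoms: water, O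
Why: Acid-catalysed hydrolysis of a ketone dimethyl ketal through the tertiary oxocarbenium ion; dilute aqueous acid at rt should suffice and does not protonate the trisubstituted alkenes at a useful rate.

Step 8
Reactants: 12 (6E)-7,11-dimethyldodeca-6,10-diene-2,3-dione
Product: 13 (3Z,6E)-2,3-bis(tert-butyldimethylsilyloxy)-7,11-dimethyldodeca-1,3,6,10-tetraene
Conditions: TBSOTf, Et3N, CH2Cl2, 0 °C to rt
Reagents that add atoms: tert-butyldimethylsilyl trifluoromethanesulfonate (TBSOTf), CC(C)(C)[Si](C)(C)OS(=O)(=O)C(F)(F)F
Why: Soft enolisation of both carbonyls by silyl triflate and tertiary amine gives the 2,3-bis(silyloxy)-1,3-diene, a known transformation of 1,2-diketones. Each carbonyl has only one enolisable neighbour, and the 3Z enol ether (chain cis to the silyloxy group, trans to C2) is expected because it avoids allylic 1,3-strain between the chain and the C1=C2 unit.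

Step 9
Reactants: 8 2-ethynyl-7-methoxy-5-(methoxymethoxy)-4H-chromen-4-one; 13 (3Z,6E)-2,3-bis(tert-butyldimethylsilyloxy)-7,11-dimethyldodeca-1,3,6,10-tetraene
Product: 15 2-[3,4-bis(tert-butyldimethylsilyloxy)-2-geranylphenyl]-7-methoxy-5-(methoxymethoxy)-4H-chromen-4-one, via cyclohexa-1,4-diene cycloadduct 14 (not isolated)
Conditions: PhMe, BHT (cat.), 130 °C, sealed tube; then DDQ, 0 °C to rt
Reagents that add atoms: none
Why: The alkyne of 8 is a vinylogous ynone (C≡C–C2=C3–C4=O) and should act as the 2π partner in a normal-demand, concerted but asynchronous [4+2] cycloaddition with the doubly oxygenated diene 13; the closest known reaction type is the Diels–Alder reaction of 2,3-bis(silyloxy)buta-1,3-dienes with acceptor alkynes followed by dehydrogenation to catechol ethers. Ring B closes as a six-membered carbocycle by this suprafacial π4s+π2s union, C5'–C6' (diene CH2 to the terminal alkyne carbon) forming slightly ahead of C1'–C2' (chain-bearing diene carbon to the internal alkyne carbon). The step needs ortho regioselectivity: the two silyloxy groups polarise the diene in opposite senses and largely cancel, so the alkyl-substituted terminus decides, leaving the larger HOMO coefficient and the smaller steric demand at the unsubstituted CH2, which pairs with the electrophilic, unhindered terminal alkyne carbon. The 3Z enol ether places the chain trans to C2 of the diene, so the s-cis conformer has no inside substituent and no 1,5-hydrogen shift is open to it. Chemoselectivity for the alkyne over the trisubstituted C2=C3 bond and the chain alkenes follows from its accessibility and conjugation. DDQ then abstracts hydride from an allylic ring position of 14 (C5' or C2') and a proton is lost from the other, driven by aromatisation; the C2' stereocentre of 14 is erased, so no stereocentre is set. TBS enol ethers are used so that the diene survives the long heating a weakly activated alkyne requires and so that 15 can be purified.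

Step 10
Reactants: 15 2-[3,4-bis(tert-butyldimethylsilyloxy)-2-geranylphenyl]-7-methoxy-5-(methoxymethoxy)-4H-chromen-4-one
Product: 16 2-(2-geranyl-3,4-dimethoxyphenyl)-7-methoxy-5-(methoxymethoxy)-4H-chromen-4-one
Conditions: CsF, MeI, DMF, rt, argon
Reagents that add atoms: iodomethane, CI
Why: Fluoride cleaves the aryl silyl ethers and the caesium phenoxides are methylated at once by MeI (one-pot desilylative Williamson etherification), so the air-sensitive free catechol does not accumulate. The pyranone, the acetal and the alkenes are inert to these conditions.

Step 11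
Reactants: 16 2-(2-geranyl-3,4-dimethoxyphenyl)-7-methoxy-5-(methoxymethoxy)-4H-chromen-4-one
Product: 17 (2S)-2-(2-geranyl-3,4-dimethoxyphenyl)-7-methoxy-5-(methoxymethoxy)chroman-4-one
Conditions: Cu(OAc)2 (cat.), (S)-DTBM-SEGPHOS (cat.), (EtO)2MeSiH, t-BuOH, PhMe, 0 °C to rt; then aq. NH4F
Reagents that add atoms: none
Why: A bisphosphine-ligated copper hydride, formed from Cu(OAc)2 and the hydrosilane, adds hydride to C2 of the chromone (asymmetric conjugate reduction, known for 2-substituted chromones), and the copper enolate is protonated by t-BuOH. The C2 stereocentre is set under catalyst control by hydride delivery to the Re face of C2, and unactivated trisubstituted alkenes are not reduced.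

Step 12
Reactants: 17 (2S)-2-(2-geranyl-3,4-dimethoxyphenyl)-7-methoxy-5-(methoxymethoxy)chroman-4-one
Product: 18 (2S)-2-(2-geranyl-3,4-dimethoxyphenyl)-5-hydroxy-7-methoxychroman-4-one
Conditions: 3 M aq. HCl, MeOH/THF, rt
Reagents that add atoms: none
Why: Acid-catalysed cleavage of the methoxymethyl acetal, accelerated by the peri carbonyl, which ends hydrogen-bonded to the liberated 5-OH. Acid does not open ring C (the retro-oxa-Michael path needs base), so the 2S centre should be retained, and brief exposure to dilute acid at rt should leave the chain alkenes intact.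

## Compound list

1 | 1-(2,6-dihydroxy-4-methoxyphenyl)ethanone | CC(=O)c1c(O)cc(OC)cc1O | starting material
2 | diethyl oxalate | CCOC(=O)C(=O)OCC | starting material
3 | ethyl 4-(2,6-dihydroxy-4-methoxyphenyl)-2,4-dioxobutanoate | CCOC(=O)C(=O)CC(=O)c1c(O)cc(OC)cc1O | intermediate (not isolated)
4 | ethyl 5-hydroxy-7-methoxy-4-oxo-4H-chromene-2-carboxylate | CCOC(=O)C1=CC(=O)c2c(O)cc(OC)cc2O1 | intermediate
5 | ethyl 7-methoxy-5-(methoxymethoxy)-4-oxo-4H-chromene-2-carboxylate | CCOC(=O)C1=CC(=O)c2c(OCOC)cc(OC)cc2O1 | intermediate
6 | 2-(hydroxymethyl)-7-methoxy-5-(methoxymethoxy)-4H-chromen-4-one | OCC1=CC(=O)c2c(OCOC)cc(OC)cc2O1 | intermediate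
7 | 7-methoxy-5-(methoxymethoxy)-4-oxo-4H-chromene-2-carbaldehyde | O=CC1=CC(=O)c2c(OCOC)cc(OC)cc2O1 | intermediate
8 | 2-ethynyl-7-methoxy-5-(methoxymethoxy)-4H-chromen-4-one | C#CC1=CC(=O)c2c(OCOC)cc(OC)cc2O1 | intermediate
9 | 3,3-dimethoxybutan-2-one | CC(=O)C(C)(OC)OC | starting material
10 | geranyl bromide, (2E)-1-bromo-3,7-dimethylocta-2,6-diene | CC(C)=CCC/C(C)=C/CBr | starting material
11 | (6E)-2,2-dimethoxy-7,11-dimethyldodeca-6,10-dien-3-one | CC(OC)(OC)C(=O)CC/C=C(\C)CCC=C(C)C | intermediate
12 | (6E)-7,11-dimethyldodeca-6,10-diene-2,3-dione | CC(=O)C(=O)CC/C=C(\C)CCC=C(C)C | intermediate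
13 | (3Z,6E)-2,3-bis(tert-butyldimethylsilyloxy)-7,11-dimethyldodeca-1,3,6,10-tetraene | C=C(O[Si](C)(C)C(C)(C)C)/C(O[Si](C)(C)C(C)(C)C)=C/C/C=C(\C)CCC=C(C)C | intermediate
14 | 2-[4,5-bis(tert-butyldimethylsilyloxy)-6-geranylcyclohexa-1,4-dien-1-yl]-7-methoxy-5-(methoxymethoxy)-4H-chromen-4-one (racemic at ring carbon 6) | COc1cc(OCOC)c2c(c1)OC(C1=CCC(O[Si](C)(C)C(C)(C)C)=C(O[Si](C)(C)C(C)(C)C)C1C/C=C(\C)CCC=C(C)C)=CC2=O | intermediate (not isolated)
15 | 2-[3,4-bis(tert-butyldimethylsilyloxy)-2-geranylphenyl]-7-methoxy-5-(methoxymethoxy)-4H-chromen-4-one | COc1cc(OCOC)c2c(c1)OC(c1ccc(O[Si](C)(C)C(C)(C)C)c(O[Si](C)(C)C(C)(C)C)c1C/C=C(\C)CCC=C(C)C)=CC2=O | intermediate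
16 | 2-(2-geranyl-3,4-dimethoxyphenyl)-7-methoxy-5-(methoxymethoxy)-4H-chromen-4-one | COc1cc(OCOC)c2c(c1)OC(c1ccc(OC)c(OC)c1C/C=C(\C)CCC=C(C)C)=CC2=O | intermediate
17 | (2S)-2-(2-geranyl-3,4-dimethoxyphenyl)-7-methoxy-5-(methoxymethoxy)chroman-4-one | COc1cc(OCOC)c2c(c1)O[C@H](c1ccc(OC)c(OC)c1C/C=C(\C)CCC=C(C)C)CC2=O | intermediate
18 | (2S)-2-(2-geranyl-3,4-dimethoxyphenyl)-5-hydroxy-7-methoxychroman-4-one | COc1cc(O)c2c(c1)O[C@H](c1ccc(OC)c(OC)c1C/C=C(\C)CCC=C(C)C)CC2=O | target

## Step count and risks

Total step count: 12. Longest linear sequence: 9 steps (steps 1–5 and 9–12, from 1). The diene branch (steps 6–8) joins at step 9.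

Steps least certain to work:

**Step 9 (key step).** The alkyne is activated only through the C2=C3–C4=O relay, so cycloaddition may be slower than thermal loss of the diene by desilylation or oligomerisation. Ortho regiocontrol may also erode, because the two silyloxy groups nearly cancel and only the alkyl terminus discriminates. The fallback moves the same ring B construction to a much stronger acceptor alkyne and builds ring C afterwards. It sets out from 13 and 1 and returns at 16.
- 13 is heated with methyl propiolate to the cycloadduct methyl 4,5-bis(tert-butyldimethylsilyloxy)-6-geranylcyclohexa-1,4-diene-1-carboxylate F1, which DDQ dehydrogenates in the same flask to methyl 3,4-bis(tert-butyldimethylsilyloxy)-2-geranylbenzoate F2.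
- CsF/MeI in DMF gives methyl 2-geranyl-3,4-dimethoxybenzoate F3.
- The polyanion of 1 (LiN(SiMe3)2, THF) is acylated by F3 in a crossed Claisen condensation to 1-(2,6-dihydroxy-4-methoxyphenyl)-3-(2-geranyl-3,4-dimethoxyphenyl)propane-1,3-dione F4.
- Cyclodehydration (NaOAc, AcOH, heat) gives 2-(2-geranyl-3,4-dimethoxyphenyl)-5-hydroxy-7-methoxy-4H-chromen-4-one F5, and NaH/MOMCl converts F5 into 16.

**Step 11.** Conversion may be poor because C2 is shielded by the ortho-substituted aryl group. Facial selectivity may be modest, and the copper enolate may open by retro-oxa-Michael reaction, which would erode the stereocentre. The fallback sets out from 16 and returns at 17.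
- Conjugate reduction with Li(s-Bu)3BH (THF, −78 °C) gives the racemic flavanone 2-(2-geranyl-3,4-dimethoxyphenyl)-7-methoxy-5-(methoxymethoxy)chroman-4-one F6.
- Kinetic resolution by asymmetric transfer hydrogenation (RuCl(p-cymene)[(R,R)-TsDPEN], HCO2H/Et3N) should reduce the 2R enantiomer to (2R,4R)-2-(2-geranyl-3,4-dimethoxyphenyl)-7-methoxy-5-(methoxymethoxy)chroman-4-ol F7 and leave 17. The catalyst antipode is the one expected from the aryl ketone model to consume the 2R ketone.

**Step 5.** Methoxide or methanol may add to C2 of the aldehyde-activated chromone (ring opening) or to the electrophilic terminus of the product alkyne. The fallback avoids alkoxide altogether; it sets out from 7 and returns at 8.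
- CBr4/PPh3 (CH2Cl2, 0 °C; first stage of a Corey–Fuchs sequence) gives 2-(2,2-dibromoethenyl)-7-methoxy-5-(methoxymethoxy)-4H-chromen-4-one F8.
- Pd(PPh3)4-catalysed hydrogenolysis with Bu3SnH removes the bromine trans to the ring and gives 2-[(Z)-2-bromoethenyl]-7-methoxy-5-(methoxymethoxy)-4H-chromen-4-one F9.
- TBAF in DMF effects anti elimination of HBr to 8.

**Step 6.** Proton transfer between product and enolate may lead to over-alkylation of the methyl ketone. The fallback uses an aza-enolate, which alkylates once; it sets out from 9 and returns at 12.
- Condensation of 9 with N,N-dimethylhydrazine gives 2-(3,3-dimethoxybutan-2-ylidene)-1,1-dimethylhydrazine F10.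
- Deprotonation (LiN(i-Pr)2, THF, 0 °C) and alkylation with 10 give 2-[(6E)-2,2-dimethoxy-7,11-dimethyldodeca-6,10-dien-3-ylidene]-1,1-dimethylhydrazine F11.
- 1 M aq. HCl in THF cleaves hydrazone and ketal together to 12.

## Further compounds

F1 | step 9 | methyl 4,5-bis(tert-butyldimethylsilyloxy)-6-geranylcyclohexa-1,4-diene-1-carboxylate (racemic, not isolated) | COC(=O)C1=CCC(O[Si](C)(C)C(C)(C)C)=C(O[Si](C)(C)C(C)(C)C)C1C/C=C(\C)CCC=C(C)C
F2 | step 9 | methyl 3,4-bis(tert-butyldimethylsilyloxy)-2-geranylbenzoate | COC(=O)c1ccc(O[Si](C)(C)C(C)(C)C)c(O[Si](C)(C)C(C)(C)C)c1C/C=C(\C)CCC=C(C)C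
F3 | step 9 | methyl 2-geranyl-3,4-dimethoxybenzoate | COC(=O)c1ccc(OC)c(OC)c1C/C=C(\C)CCC=C(C)C
F4 | step 9 | 1-(2,6-dihydroxy-4-methoxyphenyl)-3-(2-geranyl-3,4-dimethoxyphenyl)propane-1,3-dione | COc1cc(O)c(C(=O)CC(=O)c2ccc(OC)c(OC)c2C/C=C(\C)CCC=C(C)C)c(O)c1
F5 | step 9 | 2-(2-geranyl-3,4-dimethoxyphenyl)-5-hydroxy-7-methoxy-4H-chromen-4-one | COc1cc(O)c2c(c1)OC(c1ccc(OC)c(OC)c1C/C=C(\C)CCC=C(C)C)=CC2=O
F6 | step 11 | racemic 2-(2-geranyl-3,4-dimethoxyphenyl)-7-methoxy-5-(methoxymethoxy)chroman-4-one | COc1cc(OCOC)c2c(c1)OC(c1ccc(OC)c(OC)c1C/C=C(\C)CCC=C(C)C)CC2=O
F7 | step 11 | (2R,4R)-2-(2-geranyl-3,4-dimethoxyphenyl)-7-methoxy-5-(methoxymethoxy)chroman-4-ol | COc1cc(OCOC)c2c(c1)O[C@@H](c1ccc(OC)c(OC)c1C/C=C(\C)CCC=C(C)C)C[C@H]2O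
F8 | step 5 | 2-(2,2-dibromoethenyl)-7-methoxy-5-(methoxymethoxy)-4H-chromen-4-one | BrC(Br)=CC1=CC(=O)c2c(OCOC)cc(OC)cc2O1
F9 | step 5 | 2-[(Z)-2-bromoethenyl]-7-methoxy-5-(methoxymethoxy)-4H-chromen-4-one | Br/C=C\C1=CC(=O)c2c(OCOC)cc(OC)cc2O1
F10 | step 6 | 2-(3,3-dimethoxybutan-2-ylidene)-1,1-dimethylhydrazine | CC(=NN(C)C)C(C)(OC)OC
F11 | step 6 | 2-[(6E)-2,2-dimethoxy-7,11-dimethyldodeca-6,10-dien-3-ylidene]-1,1-dimethylhydrazine | CC(OC)(OC)C(=NN(C)C)CC/C=C(\C)CCC=C(C)C
A1 | alternative 1 | (2S)-2-(2-bromo-3,4-dimethoxyphenyl)-5,7-dimethoxychroman-4-one | COc1cc(OC)c2c(c1)O[C@H](c1ccc(OC)c(OC)c1Br)CC2=O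
A2 | alternative 1 | racemic 2-(2-bromo-3,4-dimethoxyphenyl)-5,7-dimethoxy-4-methylidene-4H-1,3-benzodioxine | C=C1OC(c2ccc(OC)c(OC)c2Br)Oc2cc(OC)cc(OC)c21
A3 | alternative 2 | (2S)-2-(2-geranyl-3,4-dimethoxyphenyl)-5,7-dihydroxychroman-4-one | Oc1cc(O)c2c(c1)O[C@H](c1ccc(OC)c(OC)c1C/C=C(\C)CCC=C(C)C)CC2=O
A4 | alternative 2 | (2S)-6-[(2,2-dimethyl-4-oxo-4H-1,3-dioxin-6-yl)methyl]-2-(2-geranyl-3,4-dimethoxyphenyl)-2,3-dihydro-4H-pyran-4-one | CC1(C)OC(=O)C=C(CC2=CC(=O)C[C@@H](c3ccc(OC)c(OC)c3C/C=C(\C)CCC=C(C)C)O2)O1
A5 | alternative 2 | 2-geranyl-3,4-dimethoxybenzaldehyde | O=Cc1ccc(OC)c(OC)c1C/C=C(\C)CCC=C(C)C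
A6 | alternative 3 | (2S,4S)-2-(2-geranyl-3,4-dimethoxyphenyl)-4,5,7-trimethoxychroman | COc1cc(OC)c2c(c1)O[C@H](c1ccc(OC)c(OC)c1C/C=C(\C)CCC=C(C)C)C[C@@H]2OC
A7 | alternative 3 | 1-ethenyl-2-geranyl-3,4-dimethoxybenzene | C=Cc1ccc(OC)c(OC)c1C/C=C(\C)CCC=C(C)C
A8 | alternative 3 | 2-(dimethoxymethyl)-3,5-dimethoxyphenol | COC(OC)c1c(O)cc(OC)cc1OC
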